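The route rests on cutting the cyclohexane (C-1 angelate, C-2 side chain, C-4 acetate, C-5 methyl) between C-4 and C-5, whose vicinal oxygen/methyl pair is the retron of a 2-methylcyclohexanone. The precursor is an open-chain Se-phenyl selenoester: its acyl carbon becomes C-4 and its terminal vinyl group becomes C-5 and the ring methyl. One 6-exo acyl radical cyclisation closes the ring and creates the C-4 ketone. Because C-5 is then enolisable, both epimers funnel to the equatorial methyl, and equatorial hydride attack gives the axial C-4 oxygen. The other stereocentres are relayed from methyl (R)-hydrogen 3-methylglutarate through a cis-disubstituted δ-lactone and one reagent-controlled allylation.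

Key step: step 10

Remark: ring positions C-1 to C-6 and side-chain positions C-1' to C-7' follow the name of the target throughout; the hemiester, the Grignard solution, the bromoacetate, the allylborane solution and angelic acid are taken as purchased.

Step 1
Reactants: 1 methyl (R)-hydrogen 3-methylglutarate; 2 (2-methylprop-1-en-1-yl)magnesium bromide
Product: 4 methyl (3R)-3,7-dimethyl-5-oxooct-6-enoate, via acid chloride 3 (not isolated)
Conditions: (COCl)2, DMF (cat.), CH2Cl2, 0 °C; evaporate cold; then 2 (1.05 equiv, slow addition), CuI (5 mol%), THF, −78 °C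
Reagents that add atoms: none
Why: Acid chloride formation followed by copper-catalysed acylation of the alkenyl Grignard reagent should convert the free carboxyl into the β,β-dimethyl enone at −78 °C without touching the methyl ester or C-2', provided the acid chloride is made and used cold to avoid ester/acyl chloride interchange.

Step 2
Reactants: 4 methyl (3R)-3,7-dimethyl-5-oxooct-6-enoate
Product: 6 (4R,6R)-4-methyl-6-(2-methylprop-1-en-1-yl)oxan-2-one, via hydroxy ester 5 (not isolated)
Conditions: (S)-2-methyl-CBS-oxazaborolidine (0.2 equiv), catecholborane, toluene, −78 °C; MeOH quench; then PPTS (cat.), toluene, 50 °C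
Reagents that add atoms: none
Why: In this Corey–Bakshi–Shibata reduction the alkenyl group acts as the large substituent, so the (S)-catalyst should give the (5R) allylic alcohol (the future C-4', catalyst control), and lactonisation then gives the cis-4,6-disubstituted δ-lactone with both groups equatorial.

Step 3
Reactants: 6 (4R,6R)-4-methyl-6-(2-methylprop-1-en-1-yl)oxan-2-one; 7 tert-butyl bromoacetate
Product: 8 tert-butyl 2-[(3S,4R,6R)-4-methyl-6-(2-methylprop-1-en-1-yl)-2-oxooxan-3-yl]acetate
Conditions: LiN(i-Pr)2 (LDA, 1.1 equiv), THF, −78 °C; then 7, −78 to −40 °C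
Reagents that add atoms: none
Why: Alkylation of the lithium lactone enolate should occur anti to the adjacent methyl group (substrate control), giving the all-equatorial 3,4-trans lactone, which is also the thermodynamic epimer, and so setting the future ring C-2.

Step 4
Reactants: 8 tert-butyl 2-[(3S,4R,6R)-4-methyl-6-(2-methylprop-1-en-1-yl)-2-oxooxan-3-yl]acetate
Product: 9 tert-butyl (3S,4R,6R)-6-hydroxy-3-[methoxy(methyl)carbamoyl]-4,8-dimethylnon-7-enoate
Conditions: MeNH(OMe)·HCl, AlMe3, CH2Cl2, 0 °C to rt; used at once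
Reagents that add atoms: N,O-dimethylhydroxylamine hydrochloride, CNOC.Cl
Why: Weinreb aminolysis with the dimethylaluminium amide opens the lactone at its acyl carbon, leaves the hindered tert-butyl ester and all stereocentres untouched, and releases the C-4' hydroxyl.

Step 5
Reactants: 9 tert-butyl (3S,4R,6R)-6-hydroxy-3-[methoxy(methyl)carbamoyl]-4,8-dimethylnon-7-enoate
Product: 10 tert-butyl (3S,4R,6R)-3-[methoxy(methyl)carbamoyl]-4,8-dimethyl-6-[(triethylsilyl)oxy]non-7-enoate
Conditions: Et3SiCl, imidazole, DMF, 0 °C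
Reagents that add atoms: chlorotriethylsilane, CC[Si](Cl)(CC)CC
Why: Silylation of the allylic alcohol blocks relactonisation and masks C-4' with an ether that can later be removed in the presence of the more hindered silyl ether at C-1.

Step 6
Reactants: 10 tert-butyl (3S,4R,6R)-3-[methoxy(methyl)carbamoyl]-4,8-dimethyl-6-[(triethylsilyl)oxy]non-7-enoate
Product: 11 tert-butyl (3S,4R,6R)-3-formyl-4,8-dimethyl-6-[(triethylsilyl)oxy]non-7-enoate
Conditions: i-Bu2AlH (1.3 equiv), THF, −78 °C; Rochelle salt work-up; used crude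
Reagents that add atoms: none
Why: Weinreb amide reduction stops at the aldehyde through the chelated aluminium hemiaminal, and the tert-butyl ester should not be reduced at −78 °C.

Step 7
Reactants: 11 tert-butyl (3S,4R,6R)-3-formyl-4,8-dimethyl-6-[(triethylsilyl)oxy]non-7-enoate; 12 (+)-B-allyldiisopinocampheylborane (from (−)-α-pinene, 1 M in pentane)
Product: 13 tert-butyl (3S,4R,6R)-3-[(1R)-1-hydroxybut-3-en-1-yl]-4,8-dimethyl-6-[(triethylsilyl)oxy]non-7-enoate
Conditions: 12 (1.5 equiv), Et2O, −78 °C; then NaOH aq., H2O2, 0 °C to rt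
Reagents that add atoms: none
Why: Brown allylboration through a chair Zimmerman–Traxler transition state should deliver the allyl group to the Re face of the aldehyde and give the (1R) carbinol (future ring C-1) under reagent control, against a weak opposing Felkin bias.

Step 8
Reactants: 13 tert-butyl (3S,4R,6R)-3-[(1R)-1-hydroxybut-3-en-1-yl]-4,8-dimethyl-6-[(triethylsilyl)oxy]non-7-enoate
Product: 15 (3S,4R,6R)-3-[(1R)-1-[(tert-butyldimethylsilyl)oxy]but-3-en-1-yl]-4,8-dimethyl-6-[(triethylsilyl)oxy]non-7-enoic acid, via silyl ester 14 (not isolated)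
Conditions: TBSOTf (3.5 equiv), 2,6-lutidine (5 equiv), CH2Cl2, −78 °C to rt; then aqueous methanolic K2CO3, 0 °C; acidify to pH 5
Reagents that add atoms: tert-butyldimethylsilyl trifluoromethanesulfonate, CC(C)(C)[Si](C)(C)OS(=O)(=O)C(F)(F)F
Why: The silyl triflate should silylate the hindered secondary alcohol and exchange the tert-butyl ester for a silyl ester with loss of isobutene, and mild basic methanolysis then frees only the carboxylic acid.

Step 9
Reactants: 15 (3S,4R,6R)-3-[(1R)-1-[(tert-butyldimethylsilyl)oxy]but-3-en-1-yl]-4,8-dimethyl-6-[(triethylsilyl)oxy]non-7-enoic acid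
Product: 16 Se-phenyl (3S,4R,6R)-3-[(1R)-1-[(tert-butyldimethylsilyl)oxy]but-3-en-1-yl]-4,8-dimethyl-6-[(triethylsilyl)oxy]non-7-eneselenoate
Conditions: PhSeSePh, PBu3, CH2Cl2, rt
Reagents that add atoms: diphenyl diselenide, c1ccccc1[Se][Se]c1ccccc1
Why: Selenoester formation through an acyloxyphosphonium ion that is attacked by benzeneselenolate gives the acyl radical precursor under neutral conditions.

Step 10
Reactants: 16 Se-phenyl (3S,4R,6R)-3-[(1R)-1-[(tert-butyldimethylsilyl)oxy]but-3-en-1-yl]-4,8-dimethyl-6-[(triethylsilyl)oxy]non-7-eneselenoate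
Product: 18 (2S,4R,5S)-4-[(tert-butyldimethylsilyl)oxy]-2-methyl-5-[(2R,4R)-6-methyl-4-[(triethylsilyl)oxy]hept-5-en-2-yl]cyclohexan-1-one, via axial-methyl epimer 17 (not isolated)
Conditions: Bu3SnH (1.3 equiv) and AIBN (0.2 equiv) added over 6 h to 16 (about 5 mM) in benzene, 80 °C; KF aq. work-up; then DBU (0.5 equiv), CH2Cl2, rt
Reagents that add atoms: none
Why: The tributyltin radical abstracts the phenylseleno group of 16 to give the acyl radical at the future C-4, which adds to the internal carbon of the terminal vinyl group (future C-5), and the exocyclic primary radical takes hydrogen from Bu3SnH to become the C-5 methyl, so that ring, C-4 carbonyl and methyl branch arise in one chain process. The closest known reaction type is the tin hydride-mediated acyl radical–alkene cyclisation of Se-phenyl selenoesters, a radical hydroacylation. The ring closes in the 6-exo-trig mode through a chair-like transition state in which the C-1 silyloxy group and the C-2 side chain are equatorial. The only new stereocentre, C-5, is alpha to the new ketone, so DBU should funnel the kinetic mixture of 17 and 18 to the all-equatorial 18 with the methyl cis to the C-1 oxygen, while C-1 and C-2 cannot enolise. The step needs 6-exo closure to outrun 7-endo closure, 7-exo attack on the trisubstituted side-chain alkene and direct reduction of the acyl radical: the nucleophilic acyl radical reaches the unhindered monosubstituted alkene through a six-membered transition state whereas the side-chain alkene demands a seven-membered one, and a low stationary stannane concentration disfavours bimolecular reduction yet should still trap the cyclised radical before Dowd–Beckwith ring expansion.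

Step 11
Reactants: 18 (2S,4R,5S)-4-[(tert-butyldimethylsilyl)oxy]-2-methyl-5-[(2R,4R)-6-methyl-4-[(triethylsilyl)oxy]hept-5-en-2-yl]cyclohexan-1-one
Product: 19 (1R,2S,4R,5S)-4-[(tert-butyldimethylsilyl)oxy]-2-methyl-5-[(2R,4R)-6-methyl-4-[(triethylsilyl)oxy]hept-5-en-2-yl]cyclohexan-1-ol
Conditions: LiBH(s-Bu)3 (L-Selectride), THF, −78 °C; NaOH aq., H2O2 work-up
Reagents that add atoms: none
Why: The bulky trialkylborohydride should attack the conformationally locked 2-methylcyclohexanone from the equatorial direction and give the axial C-4 alcohol cis to the C-5 methyl (substrate control).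

Step 12
Reactants: 19 (1R,2S,4R,5S)-4-[(tert-butyldimethylsilyl)oxy]-2-methyl-5-[(2R,4R)-6-methyl-4-[(triethylsilyl)oxy]hept-5-en-2-yl]cyclohexan-1-ol
Product: 21 (1R,2S,4R,5S)-5-[(2R,4R)-4-acetoxy-6-methylhept-5-en-2-yl]-4-[(tert-butyldimethylsilyl)oxy]-2-methylcyclohexyl acetate, via diol 20 (not isolated)
Conditions: PPTS, MeOH/CH2Cl2, 0 °C to rt; evaporate; then Ac2O, pyridine, DMAP (cat.), CH2Cl2, rt
Reagents that add atoms: acetic anhydride, CC(=O)OC(C)=O
Why: Mild acid methanolysis should remove the triethylsilyl ether but not the hindered secondary tert-butyldimethylsilyl ether, and acetylation of the resulting diol installs both acetates at once.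

Step 13
Reactants: 21 (1R,2S,4R,5S)-5-[(2R,4R)-4-acetoxy-6-methylhept-5-en-2-yl]-4-[(tert-butyldimethylsilyl)oxy]-2-methylcyclohexyl acetate
Product: 22 (1R,2S,4R,5S)-5-[(2R,4R)-4-acetoxy-6-methylhept-5-en-2-yl]-4-hydroxy-2-methylcyclohexyl acetate
Conditions: HF·pyridine, pyridine, THF, 0 °C to rt
Reagents that add atoms: none
Why: Buffered fluoride desilylation should free the C-1 hydroxyl without acyl migration or ionisation of the allylic acetate.

Step 14
Reactants: 22 (1R,2S,4R,5S)-5-[(2R,4R)-4-acetoxy-6-methylhept-5-en-2-yl]-4-hydroxy-2-methylcyclohexyl acetate; 23 angelic acid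
Product: 25 (1R,2S,4R,5S)-4-acetoxy-2-[(2R,4R)-4-acetoxy-6-methylhept-5-en-2-yl]-5-methylcyclohexyl (2Z)-2-methylbut-2-enoate, via mixed anhydride 24 (not isolated)
Conditions: 23, 2,4,6-trichlorobenzoyl chloride, Et3N, toluene, rt; then 22, toluene, 80 °C (no DMAP)
Reagents that add atoms: none
Why: Yamaguchi-type esterification through the 2,4,6-trichlorobenzoyl mixed anhydride, run without a nucleophilic catalyst, should acylate the equatorial C-1 alcohol while keeping the (Z) geometry of the angelate.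

Compound list
1 | (3R)-5-methoxy-3-methyl-5-oxopentanoic acid (methyl (R)-hydrogen 3-methylglutarate) | COC(=O)C[C@H](C)CC(=O)O | starting material
2 | (2-methylprop-1-en-1-yl)magnesium bromide | CC(C)=C[Mg]Br | starting material
3 | methyl (3S)-5-chloro-3-methyl-5-oxopentanoate | COC(=O)C[C@H](C)CC(=O)Cl | intermediate
4 | methyl (3R)-3,7-dimethyl-5-oxooct-6-enoate | COC(=O)C[C@H](C)CC(=O)C=C(C)C | intermediate
5 | methyl (3R,5R)-5-hydroxy-3,7-dimethyloct-6-enoate | COC(=O)C[C@H](C)C[C@H](C=C(C)C)O | intermediate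
6 | (4R,6R)-4-methyl-6-(2-methylprop-1-en-1-yl)oxan-2-one | O=C1C[C@H](C)C[C@H](C=C(C)C)O1 | intermediate
7 | tert-butyl bromoacetate | BrCC(=O)OC(C)(C)C | starting material
8 | tert-butyl 2-[(3S,4R,6R)-4-methyl-6-(2-methylprop-1-en-1-yl)-2-oxooxan-3-yl]acetate | O=C1[C@@H](CC(=O)OC(C)(C)C)[C@H](C)C[C@H](C=C(C)C)O1 | intermediate
9 | tert-butyl (3S,4R,6R)-6-hydroxy-3-[methoxy(methyl)carbamoyl]-4,8-dimethylnon-7-enoate | CON(C)C(=O)[C@@H](CC(=O)OC(C)(C)C)[C@H](C)C[C@H](C=C(C)C)O | intermediate
10 | tert-butyl (3S,4R,6R)-3-[methoxy(methyl)carbamoyl]-4,8-dimethyl-6-[(triethylsilyl)oxy]non-7-enoate | CON(C)C(=O)[C@@H](CC(=O)OC(C)(C)C)[C@H](C)C[C@H](C=C(C)C)O[Si](CC)(CC)CC | intermediate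
11 | tert-butyl (3S,4R,6R)-3-formyl-4,8-dimethyl-6-[(triethylsilyl)oxy]non-7-enoate | O=C[C@@H](CC(=O)OC(C)(C)C)[C@H](C)C[C@H](C=C(C)C)O[Si](CC)(CC)CC | intermediate
12 | (+)-B-allyldiisopinocampheylborane (isopinocampheyl groups from (−)-α-pinene) | C=CCB([C@H]1C[C@H]2C[C@@H]([C@@H]1C)C2(C)C)[C@H]1C[C@H]2C[C@@H]([C@@H]1C)C2(C)C | starting material
13 | tert-butyl (3S,4R,6R)-3-[(1R)-1-hydroxybut-3-en-1-yl]-4,8-dimethyl-6-[(triethylsilyl)oxy]non-7-enoate | O[C@H](CC=C)[C@@H](CC(=O)OC(C)(C)C)[C@H](C)C[C@H](C=C(C)C)O[Si](CC)(CC)CC | intermediate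
14 | tert-butyldimethylsilyl (3S,4R,6R)-3-[(1R)-1-[(tert-butyldimethylsilyl)oxy]but-3-en-1-yl]-4,8-dimethyl-6-[(triethylsilyl)oxy]non-7-enoate | CC(C)(C)[Si](C)(C)O[C@H](CC=C)[C@@H](CC(=O)O[Si](C)(C)C(C)(C)C)[C@H](C)C[C@H](C=C(C)C)O[Si](CC)(CC)CC | intermediate
15 | (3S,4R,6R)-3-[(1R)-1-[(tert-butyldimethylsilyl)oxy]but-3-en-1-yl]-4,8-dimethyl-6-[(triethylsilyl)oxy]non-7-enoic acid | CC(C)(C)[Si](C)(C)O[C@H](CC=C)[C@@H](CC(=O)O)[C@H](C)C[C@H](C=C(C)C)O[Si](CC)(CC)CC | intermediate
16 | Se-phenyl (3S,4R,6R)-3-[(1R)-1-[(tert-butyldimethylsilyl)oxy]but-3-en-1-yl]-4,8-dimethyl-6-[(triethylsilyl)oxy]non-7-eneselenoate | CC(C)(C)[Si](C)(C)O[C@H](CC=C)[C@@H](CC(=O)[Se]c1ccccc1)[C@H](C)C[C@H](C=C(C)C)O[Si](CC)(CC)CC | intermediate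
17 | (2R,4R,5S)-4-[(tert-butyldimethylsilyl)oxy]-2-methyl-5-[(2R,4R)-6-methyl-4-[(triethylsilyl)oxy]hept-5-en-2-yl]cyclohexan-1-one | CC(C)(C)[Si](C)(C)O[C@@H]1C[C@@H](C)C(=O)C[C@H]1[C@H](C)C[C@H](C=C(C)C)O[Si](CC)(CC)CC | intermediate
18 | (2S,4R,5S)-4-[(tert-butyldimethylsilyl)oxy]-2-methyl-5-[(2R,4R)-6-methyl-4-[(triethylsilyl)oxy]hept-5-en-2-yl]cyclohexan-1-one | CC(C)(C)[Si](C)(C)O[C@@H]1C[C@H](C)C(=O)C[C@H]1[C@H](C)C[C@H](C=C(C)C)O[Si](CC)(CC)CC | intermediate
19 | (1R,2S,4R,5S)-4-[(tert-butyldimethylsilyl)oxy]-2-methyl-5-[(2R,4R)-6-methyl-4-[(triethylsilyl)oxy]hept-5-en-2-yl]cyclohexan-1-ol | CC(C)(C)[Si](C)(C)O[C@@H]1C[C@H](C)[C@H](O)C[C@H]1[C@H](C)C[C@H](C=C(C)C)O[Si](CC)(CC)CC | intermediate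
20 | (1R,2S,4R,5S)-4-[(tert-butyldimethylsilyl)oxy]-5-[(2R,4R)-4-hydroxy-6-methylhept-5-en-2-yl]-2-methylcyclohexan-1-ol | CC(C)(C)[Si](C)(C)O[C@@H]1C[C@H](C)[C@H](O)C[C@H]1[C@H](C)C[C@H](C=C(C)C)O | intermediate
21 | (1R,2S,4R,5S)-5-[(2R,4R)-4-acetoxy-6-methylhept-5-en-2-yl]-4-[(tert-butyldimethylsilyl)oxy]-2-methylcyclohexyl acetate | CC(C)(C)[Si](C)(C)O[C@@H]1C[C@H](C)[C@H](OC(C)=O)C[C@H]1[C@H](C)C[C@H](C=C(C)C)OC(C)=O | intermediate
22 | (1R,2S,4R,5S)-5-[(2R,4R)-4-acetoxy-6-methylhept-5-en-2-yl]-4-hydroxy-2-methylcyclohexyl acetate | O[C@@H]1C[C@H](C)[C@H](OC(C)=O)C[C@H]1[C@H](C)C[C@H](C=C(C)C)OC(C)=O | intermediate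
23 | angelic acid, (2Z)-2-methylbut-2-enoic acid | C/C=C(/C)C(=O)O | starting material
24 | (2Z)-2-methylbut-2-enoic 2,4,6-trichlorobenzoic anhydride | C/C=C(/C)C(=O)OC(=O)c1c(Cl)cc(Cl)cc1Cl | intermediate
25 | (1R,2S,4R,5S)-4-acetoxy-2-[(2R,4R)-4-acetoxy-6-methylhept-5-en-2-yl]-5-methylcyclohexyl (2Z)-2-methylbut-2-enoate | C/C=C(/C)C(=O)O[C@@H]1C[C@H](C)[C@H](OC(C)=O)C[C@H]1[C@H](C)C[C@H](C=C(C)C)OC(C)=O | target

Total step count: 14. Longest linear sequence: 14 steps (from 1).

Steps most likely to fail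

Step 10. The acyl radical may take hydrogen from the stannane or lose carbon monoxide before it closes, or closure may leak into seven-membered modes (7-endo attack, or ring expansion of the cyclised radical). The fallback replaces the acyl radical by a ketyl radical anion, which has neither a decarbonylation nor a ring-expansion pathway. It sets out from acid 15 and comes back at ketone 18. The acid would be reduced through its mixed carbonic anhydride (i-BuOCOCl, N-methylmorpholine, THF, −15 °C; NaBH4, MeOH) to the primary alcohol F1 and oxidised with Dess–Martin periodinane to the aldehyde F2. SmI2 with HMPA and t-BuOH in THF should then effect a 6-exo ketyl–olefin cyclisation in which the C-4 ketyl carbon adds to C-5, giving the cyclohexanol F3 (drawn as the expected trans isomer; any C-4 or C-5 isomers converge in the next operation). Dess–Martin oxidation and DBU equilibration would return 18.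

Step 8. The allylic triethylsilyl ether may ionise or be lost during the prolonged silyl triflate exposure that the ester exchange needs, or the exchange may stay incomplete. The fallback removes the tert-butyl group by acyl transfer instead of Lewis acid. It sets out from 13 and comes back at silyl ester 14. Catalytic NaH in THF should close the cis-γ-lactone F4 with loss of tert-butanol, and LiOH in THF/H2O would open it to the lithium hydroxy carboxylate F5. Without acidification this salt would be silylated on both oxygens (TBSOTf, 2,6-lutidine, CH2Cl2, −78 °C, short contact) to give 14, which is hydrolysed to 15 as in the route.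

Step 14. The (Z)-2-methylbut-2-enoyl unit may isomerise to the (E) isomer during activation, and acylation of the hindered equatorial alcohol may be sluggish. The fallback builds the (Z) alkene on the ester instead of transferring it. It sets out from 22 and comes back at target 25. Esterification with 2-[bis(2,2,2-trifluoroethoxy)phosphoryl]propanoic acid (DCC, DMAP, CH2Cl2) would give the phosphonate F6, a mixture at the phosphorus-bearing carbon, which becomes sp2. Still–Gennari olefination with acetaldehyde (KN(SiMe3)2, 18-crown-6, THF, −78 °C) should then give the (Z)-trisubstituted enoate 25.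

Further compounds
F1 | step 10 | (3S,4R,6R)-3-[(1R)-1-[(tert-butyldimethylsilyl)oxy]but-3-en-1-yl]-4,8-dimethyl-6-[(triethylsilyl)oxy]non-7-en-1-ol | CC(C)(C)[Si](C)(C)O[C@H](CC=C)[C@@H](CCO)[C@H](C)C[C@H](C=C(C)C)O[Si](CC)(CC)CC
F2 | step 10 | (3S,4R,6R)-3-[(1R)-1-[(tert-butyldimethylsilyl)oxy]but-3-en-1-yl]-4,8-dimethyl-6-[(triethylsilyl)oxy]non-7-enal | CC(C)(C)[Si](C)(C)O[C@H](CC=C)[C@@H](CC=O)[C@H](C)C[C@H](C=C(C)C)O[Si](CC)(CC)CC
F3 | step 10 | (1S,2S,4R,5S)-4-[(tert-butyldimethylsilyl)oxy]-2-methyl-5-[(2R,4R)-6-methyl-4-[(triethylsilyl)oxy]hept-5-en-2-yl]cyclohexan-1-ol | CC(C)(C)[Si](C)(C)O[C@@H]1C[C@H](C)[C@@H](O)C[C@H]1[C@H](C)C[C@H](C=C(C)C)O[Si](CC)(CC)CC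
F4 | step 8 | (4S,5R)-4-[(2R,4R)-6-methyl-4-[(triethylsilyl)oxy]hept-5-en-2-yl]-5-(prop-2-en-1-yl)oxolan-2-one | O=C1C[C@@H]([C@H](C)C[C@H](C=C(C)C)O[Si](CC)(CC)CC)[C@@H](CC=C)O1
F5 | step 8 | lithium (3S,4R,6R)-3-[(1R)-1-hydroxybut-3-en-1-yl]-4,8-dimethyl-6-[(triethylsilyl)oxy]non-7-enoate | O[C@H](CC=C)[C@@H](CC(=O)[O-])[C@H](C)C[C@H](C=C(C)C)O[Si](CC)(CC)CC.[Li+]
F6 | step 14 | (1R,2S,4R,5S)-4-acetoxy-2-[(2R,4R)-4-acetoxy-6-methylhept-5-en-2-yl]-5-methylcyclohexyl 2-[bis(2,2,2-trifluoroethoxy)phosphoryl]propanoate | CC(P(=O)(OCC(F)(F)F)OCC(F)(F)F)C(=O)O[C@@H]1C[C@H](C)[C@H](OC(C)=O)C[C@H]1[C@H](C)C[C@H](C=C(C)C)OC(C)=O
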